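## Retrosynthetic overview

1. Target 26 ⇒ triol 24 + two units of 4-hydroxybenzoic acid 25 (double Mitsunobu C–O disconnection, no phenol protection).
2. 24 ⇒ silyl-protected 7-methoxy-dihydrobenzofuran 23 ⇒ 7-phenol 22.
3. Key disconnection: ring B (benzene ring of the benzofuran) and ring C (dihydrofuran) of 22 are cut together back to furyl alkynyl ether 20. In the forward sense a gold-catalysed furan–yne benzannulation turns the furan oxygen into the 7-OH, the two alkyne carbons into C7a and C7, and the furan C4 substituent into the C5 side chain.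
4. 20 ⇒ alcohol 15 + trichloroethylene 16; 15 ⇒ bromofuran 13 + vinyl boronate 14; the C2/C3 stereodiad ⇒ Evans syn-aldol of furylacetyl imide 9 with aldehyde 2.
5. Ring order: ring A (syringyl) and the furan are bought; rings B and C form together in step 10; the two 4-hydroxybenzoate rings are attached last.

Assumption: the SMILES is read as the (2S,3R)-trans isomer; 3, 7, 14, 16 and 25 are taken as catalogue chemicals (TIPS = triisopropylsilyl, TBS = tert-butyldimethylsilyl).

## Route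

Step 1
Reactants: 1 syringaldehyde
Product: 2 3,5-dimethoxy-4-(TIPS-oxy)benzaldehyde
Conditions: TIPSCl, imidazole, DMF, rt
Reagents that add atoms: chlorotriisopropylsilane (TIPSCl), CC(C)[Si](Cl)(C(C)C)C(C)C
Why: Imidazole-mediated silyl ether formation masks the phenol for the enolate and organolithium steps ahead, and the hindered aryl TIPS ether is chosen because it survives KH and n-BuLi; no stereocentre.

Step 2
Reactants: 3 4-bromofuran-2-carbaldehyde
Product: 5 2-(4-bromofuran-2-yl)acetonitrile, via N-(1-tosylalkenyl)formamide 4 (not isolated)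
Conditions: TosMIC, t-BuOK, DME, −50 °C; then MeOH, reflux
Reagents that add atoms: p-toluenesulfonylmethyl isocyanide (TosMIC), Cc1ccc(cc1)S(=O)(=O)C[N+]#[C-]
Why: van Leusen reductive cyanation: the TosMIC anion adds to the aldehyde, the adduct collapses to 4, and methanolysis expels formate and sulfinate to leave the one-carbon-homologated nitrile; no stereocentre.

Step 3
Reactants: 5 2-(4-bromofuran-2-yl)acetonitrile
Product: 6 2-(4-bromofuran-2-yl)acetic acid
Conditions: NaOH, EtOH/H2O, reflux; then HCl (aq), 0 °C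
Reagents that add atoms: water, O; sodium hydroxide, [Na+].[OH-]
Why: Base hydrolysis of the nitrile to the carboxylate, which the bromofuran tolerates; no stereocentre.

Step 4
Reactants: 6 2-(4-bromofuran-2-yl)acetic acid; 7 (S)-4-benzyl-1,3-oxazolidin-2-one
Product: 9 (4S)-4-benzyl-3-[2-(4-bromofuran-2-yl)acetyl]-1,3-oxazolidin-2-one, via mixed pivalic anhydride 8 (not isolated)
Conditions: PivCl, Et3N, THF, −20 °C; then 7, LiCl, rt
Reagents that add atoms: none
Why: One-pot mixed-anhydride N-acylation of the Evans auxiliary (LiCl-promoted), which attacks the less hindered furylacetyl carbonyl of 8; the auxiliary stereocentre is untouched.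

Step 5
Reactants: 9 (4S)-4-benzyl-3-[2-(4-bromofuran-2-yl)acetyl]-1,3-oxazolidin-2-one; 2 3,5-dimethoxy-4-(TIPS-oxy)benzaldehyde
Product: 11 (4S)-4-benzyl-3-[(2R,3S)-2-(4-bromofuran-2-yl)-3-hydroxy-3-(3,5-dimethoxy-4-TIPS-oxyphenyl)propanoyl]-1,3-oxazolidin-2-one, via Z-boron enolate 10 (not isolated)
Conditions: Bu2BOTf, i-Pr2NEt, CH2Cl2, 0 °C; then 2, −78 → 0 °C; pH 7 buffer, MeOH, H2O2, 0 °C
Reagents that add atoms: none
Why: Evans syn-aldol: the Z-boron enolate 10 reacts through a closed Zimmerman–Traxler chair in which the aldehyde approaches the enolate face opposite the benzyl group of the (S)-auxiliary, which sets both stereocentres at once (2R,3S, the future C3 and C2 of the target) in the syn relationship that corresponds to the trans ring.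

Step 6
Reactants: 11 (the syn-aldol adduct)
Product: 12 (1S,2R)-2-(4-bromofuran-2-yl)-1-(3,5-dimethoxy-4-TIPS-oxyphenyl)propane-1,3-diol
Conditions: LiBH4, MeOH (1 equiv), THF, 0 °C
Reagents that add atoms: none
Why: Reductive cleavage of the imide (hydride attack at the exocyclic carbonyl) gives the primary alcohol and releases the auxiliary at 0 °C without retro-aldol, so both stereocentres are kept.

Step 7
Reactants: 12 (the 1,3-diol)
Product: 13 (1S,2R)-2-(4-bromofuran-2-yl)-1-(3,5-dimethoxy-4-TIPS-oxyphenyl)-3-(TIPS-oxy)propan-1-ol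
Conditions: TIPSCl, imidazole, CH2Cl2, 0 °C
Reagents that add atoms: chlorotriisopropylsilane (TIPSCl), CC(C)[Si](Cl)(C(C)C)C(C)C
Why: Sterically controlled silylation of the primary over the hindered benzylic secondary hydroxyl; TIPS is used because it resists 1,5 O-to-O silyl migration under the alkoxide conditions of step 9.

Step 8
Reactants: 13 (the bromofuran alcohol); 14 (E)-3-(TBS-oxy)prop-1-enylboronic acid pinacol ester
Product: 15 (1S,2R)-2-{4-[(E)-3-(TBS-oxy)prop-1-enyl]furan-2-yl}-1-(3,5-dimethoxy-4-TIPS-oxyphenyl)-3-(TIPS-oxy)propan-1-ol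
Conditions: Pd(OAc)2 (divalent palladium precatalyst), SPhos, K3PO4, THF/H2O, 60 °C
Reagents that add atoms: none
Why: Suzuki–Miyaura coupling of the 3-bromofuran-type C–Br bond with the alkenyl boronate proceeds with retention of the E geometry and installs the future C5 side chain before any organolithium is used.

Step 9
Reactants: 15 (the alkenylfuran alcohol); 16 trichloroethylene
Product: 20 (1S,2R)-1-(ethynyloxy)-2-{4-[(E)-3-(TBS-oxy)prop-1-enyl]furan-2-yl}-1-(3,5-dimethoxy-4-TIPS-oxyphenyl)-3-(TIPS-oxy)propane, via dichlorovinyl ether 17 (not isolated), via chloroethynyl ether 18 (not isolated), via lithium alkynyl ether 19 (not isolated)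
Conditions: KH, THF, 0 °C; 16, rt; then n-BuLi, −78 → −40 °C; MeOH, −78 °C
Reagents that add atoms: none
Why: Alkynyl ether synthesis from trichloroethylene: the potassium alkoxide adds to dichloroacetylene formed in the flask to give 17, n-BuLi eliminates HCl to 18 and exchanges Cl for Li to 19, and protonation gives 20; the C–O bond at the stereocentre is never broken, so configuration is retained.

Step 10
Reactants: 20 (the furyl alkynyl ether)
Product: 23 (2S,3R)-2-(3,5-dimethoxy-4-TIPS-oxyphenyl)-7-methoxy-3-(TIPS-oxymethyl)-5-[(E)-3-(TBS-oxy)prop-1-enyl]-2,3-dihydro-1-benzofuran, via arene oxide 21 (not isolated), via benzofuran-7-ol 22 (not isolated)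
Conditions: Ph3PAuNTf2 (3 mol %, monovalent gold), 4 Å MS, CH2Cl2, −20 °C → rt; then solvent switch to acetone, K2CO3, MeI, rt
Reagents that add atoms: iodomethane, CI
Why: Gold-catalysed furan–yne phenol synthesis (Hashmi type, known for 2-(furan-2-yl)ethyl alkynyl ethers): gold activates the alkynyl ether at its O-bearing carbon, furan C2 attacks in a 5-exo mode to a cyclopropyl gold carbene, the furan opens to a carbonyl carbene that closes to oxepine/arene oxide 21, and 21 opens toward the O1-stabilised cation to phenol 22, so ring B and ring C are made in one operation with the furan oxygen delivered to C7 and the two preset stereocentres untouched; Williamson methylation in the same flask gives 23.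

Step 11
Reactants: 23 (the tris-silyl ether)
Product: 24 (2S,3R)-2-(4-hydroxy-3,5-dimethoxyphenyl)-3-(hydroxymethyl)-5-[(E)-3-hydroxyprop-1-enyl]-7-methoxy-2,3-dihydro-1-benzofuran
Conditions: TBAF, AcOH, THF, 0 °C → rt
Reagents that add atoms: none
Why: Fluoride desilylation removes all three silyl ethers at once, and the acetic acid buffer keeps the liberated para-phenol from opening the C2–O1 benzylic ether through a quinone methide, so C2 and C3 are not scrambled.

Step 12
Reactants: 24 (the triol); 25 4-hydroxybenzoic acid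
Product: 26 quiquesetinerviusin B
Conditions: 25 (2.2 equiv), PPh3, DIAD, THF, 0 °C → rt
Reagents that add atoms: none
Why: Double Mitsunobu esterification: only the carboxylic acid is acidic enough to be the pronucleophile and only the two primary alcohols are activated as oxyphosphonium ions, so the three phenols stay free and the stereocentres (neither at a reacting carbon) are untouched.

## Compound list

1 | syringaldehyde (4-hydroxy-3,5-dimethoxybenzaldehyde) | COc1cc(C=O)cc(OC)c1O | starting material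
2 | 3,5-dimethoxy-4-(TIPS-oxy)benzaldehyde | COc1cc(C=O)cc(OC)c1O[Si](C(C)C)(C(C)C)C(C)C | intermediate
3 | 4-bromofuran-2-carbaldehyde | O=Cc1cc(Br)co1 | starting material
4 | N-[2-(4-bromofuran-2-yl)-1-tosylethenyl]formamide (alkene geometry undefined; not isolated) | O=CNC(=Cc1cc(Br)co1)S(=O)(=O)c1ccc(C)cc1 | intermediate
5 | 2-(4-bromofuran-2-yl)acetonitrile | N#CCc1cc(Br)co1 | intermediate
6 | 2-(4-bromofuran-2-yl)acetic acid | OC(=O)Cc1cc(Br)co1 | intermediate
7 | (S)-4-benzyl-1,3-oxazolidin-2-one | O=C1N[C@@H](Cc2ccccc2)CO1 | starting material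
8 | 2-(4-bromofuran-2-yl)acetic pivalic anhydride (not isolated) | CC(C)(C)C(=O)OC(=O)Cc1cc(Br)co1 | intermediate
9 | (4S)-4-benzyl-3-[2-(4-bromofuran-2-yl)acetyl]-1,3-oxazolidin-2-one | O=C(Cc1cc(Br)co1)N1[C@@H](Cc2ccccc2)COC1=O | intermediate
10 | Z-dibutylboron enolate of 9 (O–B and furyl cis; not isolated) | CCCCB(CCCC)O/C(=C\c1cc(Br)co1)N1[C@@H](Cc2ccccc2)COC1=O | intermediate
11 | (4S)-4-benzyl-3-[(2R,3S)-2-(4-bromofuran-2-yl)-3-hydroxy-3-(3,5-dimethoxy-4-TIPS-oxyphenyl)propanoyl]-1,3-oxazolidin-2-one | COc1cc([C@H]([C@H](c2cc(Br)co2)C(=O)N2[C@@H](Cc3ccccc3)COC2=O)O)cc(OC)c1O[Si](C(C)C)(C(C)C)C(C)C | intermediate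
12 | (1S,2R)-2-(4-bromofuran-2-yl)-1-(3,5-dimethoxy-4-TIPS-oxyphenyl)propane-1,3-diol | COc1cc([C@H]([C@H](c2cc(Br)co2)CO)O)cc(OC)c1O[Si](C(C)C)(C(C)C)C(C)C | intermediate
13 | (1S,2R)-2-(4-bromofuran-2-yl)-1-(3,5-dimethoxy-4-TIPS-oxyphenyl)-3-(TIPS-oxy)propan-1-ol | COc1cc([C@H]([C@H](c2cc(Br)co2)CO[Si](C(C)C)(C(C)C)C(C)C)O)cc(OC)c1O[Si](C(C)C)(C(C)C)C(C)C | intermediate
14 | (E)-3-(TBS-oxy)prop-1-enylboronic acid pinacol ester | CC(C)(C)[Si](C)(C)OC/C=C/B1OC(C)(C)C(C)(C)O1 | starting material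
15 | (1S,2R)-2-{4-[(E)-3-(TBS-oxy)prop-1-enyl]furan-2-yl}-1-(3,5-dimethoxy-4-TIPS-oxyphenyl)-3-(TIPS-oxy)propan-1-ol | COc1cc([C@H]([C@H](c2cc(/C=C/CO[Si](C)(C)C(C)(C)C)co2)CO[Si](C(C)C)(C(C)C)C(C)C)O)cc(OC)c1O[Si](C(C)C)(C(C)C)C(C)C | intermediate
16 | trichloroethylene | ClC=C(Cl)Cl | starting material
17 | (E)-1,2-dichlorovinyl ether of 15 (Cl on the O-bound carbon, the two Cl trans; not isolated) | COc1cc([C@H]([C@H](c2cc(/C=C/CO[Si](C)(C)C(C)(C)C)co2)CO[Si](C(C)C)(C(C)C)C(C)C)O/C(Cl)=C\Cl)cc(OC)c1O[Si](C(C)C)(C(C)C)C(C)C | intermediate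
18 | chloroethynyl ether of 15 (not isolated) | COc1cc([C@H]([C@H](c2cc(/C=C/CO[Si](C)(C)C(C)(C)C)co2)CO[Si](C(C)C)(C(C)C)C(C)C)OC#CCl)cc(OC)c1O[Si](C(C)C)(C(C)C)C(C)C | intermediate
19 | 2-lithioethynyl ether of 15 (not isolated) | COc1cc([C@H]([C@H](c2cc(/C=C/CO[Si](C)(C)C(C)(C)C)co2)CO[Si](C(C)C)(C(C)C)C(C)C)OC#C[Li])cc(OC)c1O[Si](C(C)C)(C(C)C)C(C)C | intermediate
20 | (1S,2R)-1-(ethynyloxy)-2-{4-[(E)-3-(TBS-oxy)prop-1-enyl]furan-2-yl}-1-(3,5-dimethoxy-4-TIPS-oxyphenyl)-3-(TIPS-oxy)propane | COc1cc([C@H]([C@H](c2cc(/C=C/CO[Si](C)(C)C(C)(C)C)co2)CO[Si](C(C)C)(C(C)C)C(C)C)OC#C)cc(OC)c1O[Si](C(C)C)(C(C)C)C(C)C | intermediate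
21 | 6,7-arene oxide of the (2S,3R)-dihydrobenzofuran (oxirane carbons undefined; in equilibrium with its oxepine; not isolated) | COc1cc([C@H]2OC3=C(C=C(/C=C/CO[Si](C)(C)C(C)(C)C)C4OC34)[C@@H]2CO[Si](C(C)C)(C(C)C)C(C)C)cc(OC)c1O[Si](C(C)C)(C(C)C)C(C)C | intermediate
22 | (2S,3R)-2-(3,5-dimethoxy-4-TIPS-oxyphenyl)-3-(TIPS-oxymethyl)-5-[(E)-3-(TBS-oxy)prop-1-enyl]-2,3-dihydro-1-benzofuran-7-ol (not isolated) | COc1cc([C@H]2Oc3c(O)cc(/C=C/CO[Si](C)(C)C(C)(C)C)cc3[C@@H]2CO[Si](C(C)C)(C(C)C)C(C)C)cc(OC)c1O[Si](C(C)C)(C(C)C)C(C)C | intermediate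
23 | (2S,3R)-2-(3,5-dimethoxy-4-TIPS-oxyphenyl)-7-methoxy-3-(TIPS-oxymethyl)-5-[(E)-3-(TBS-oxy)prop-1-enyl]-2,3-dihydro-1-benzofuran | COc1cc([C@H]2Oc3c(OC)cc(/C=C/CO[Si](C)(C)C(C)(C)C)cc3[C@@H]2CO[Si](C(C)C)(C(C)C)C(C)C)cc(OC)c1O[Si](C(C)C)(C(C)C)C(C)C | intermediate
24 | (2S,3R)-2-(4-hydroxy-3,5-dimethoxyphenyl)-3-(hydroxymethyl)-5-[(E)-3-hydroxyprop-1-enyl]-7-methoxy-2,3-dihydro-1-benzofuran | COc1cc([C@H]2Oc3c(OC)cc(/C=C/CO)cc3[C@@H]2CO)cc(OC)c1O | intermediate
25 | 4-hydroxybenzoic acid | OC(=O)c1ccc(O)cc1 | starting material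
26 | quiquesetinerviusin B: [(2S,3R)-2-(4-hydroxy-3,5-dimethoxyphenyl)-5-[(E)-3-(4-hydroxybenzoyloxy)prop-1-enyl]-7-methoxy-2,3-dihydro-1-benzofuran-3-yl]methyl 4-hydroxybenzoate | COc1cc([C@H]2Oc3c(OC)cc(/C=C/COC(=O)c4ccc(O)cc4)cc3[C@@H]2COC(=O)c2ccc(O)cc2)cc(OC)c1O | target

## Step count and risk

Total step count: 12. Longest linear sequence: 11 steps (3 → 26, steps 2 to 12); step 1 is the only side branch.

Three steps most likely to fail:

**Step 10 (gold cascade).** The benzylic alkynyl ether can ionise or hydrate under gold before the furan attacks. A furan with no C5 substituent and a C4 alkenyl group is untested, and the alkenyl group could divert arene-oxide opening toward the 6-phenol.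

Fallback, setting out from 2 and coming back at 24: give up the construction of ring B and close ring C on a bought arene. Commercial 5-bromo-2-hydroxy-3-methoxybenzaldehyde is protected with MOMCl and i-Pr2NEt as MOM ether F3. It is homologated as in steps 2 to 4: TosMIC to nitrile F4, NaOH to acid F5, PivCl then 7 to imide F6. The boron enolate of F6 is added to 2 as in step 5 to give syn-aldol adduct F7, and LiBH4 gives diol F8. HCl in MeOH/THF removes the MOM group, and the freed phenol closes onto the benzylic cation to give trans-bromodihydrobenzofuran F9 (C3 from the aldol, C2 under thermodynamic control). Suzuki coupling with 14 gives alkene F10, and TBAF/AcOH returns triol 24.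

**Step 9 (alkynyl ether formation).** The hindered benzylic alkoxide may add sluggishly, silyl groups may migrate under KH, and 20 is thermally labile (sigmatropic or retro-ene loss of ketene), so it must be used cold and at once.

Fallback, setting out from 15 and coming back at 19 (and hence 20): formic acetic anhydride and pyridine convert 15 into formate ester F1. Dibromomethylenation of the formate carbonyl with CBr4 and PPh3 in CH2Cl2 gives 2,2-dibromovinyl ether F2. n-BuLi at −78 °C effects Br/Li exchange and Fritsch–Buttenberg–Wiechell-type elimination to the lithium alkynyl ether 19, which is quenched as before. This builds the alkyne from the formate carbon and CBr4 and never exposes the substrate to KH.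

**Step 12 (double Mitsunobu with a free phenolic acid on a triol that carries a free phenol).** Phenol O-alkylation or ionisation of the activated cinnamyl alcohol (allylic transposition) could erode the yield.

Fallback, setting out from 23 and coming back at 26 (bypassing 24): aqueous HCl in THF cleaves the two alkyl silyl ethers but not the aryl TIPS ether and gives diol F11. Carbodiimide esterification (EDC, DMAP, CH2Cl2) with commercial 4-(tert-butyldimethylsilyloxy)benzoic acid gives bis-ester F12. TBAF/AcOH then removes the three aryl silyl groups to give 26.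

## Further compounds

F1 | step 9 | formate ester of 15 | COc1cc([C@H]([C@H](c2cc(/C=C/CO[Si](C)(C)C(C)(C)C)co2)CO[Si](C(C)C)(C(C)C)C(C)C)OC=O)cc(OC)c1O[Si](C(C)C)(C(C)C)C(C)C
F2 | step 9 | 2,2-dibromovinyl ether of 15 | COc1cc([C@H]([C@H](c2cc(/C=C/CO[Si](C)(C)C(C)(C)C)co2)CO[Si](C(C)C)(C(C)C)C(C)C)OC=C(Br)Br)cc(OC)c1O[Si](C(C)C)(C(C)C)C(C)C
F3 | step 10 | 5-bromo-3-methoxy-2-(methoxymethoxy)benzaldehyde | COCOc1c(OC)cc(Br)cc1C=O
F4 | step 10 | 2-[5-bromo-3-methoxy-2-(methoxymethoxy)phenyl]acetonitrile | COCOc1c(OC)cc(Br)cc1CC#N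
F5 | step 10 | 2-[5-bromo-3-methoxy-2-(methoxymethoxy)phenyl]acetic acid | COCOc1c(OC)cc(Br)cc1CC(=O)O
F6 | step 10 | (4S)-4-benzyl-3-{2-[5-bromo-3-methoxy-2-(methoxymethoxy)phenyl]acetyl}-1,3-oxazolidin-2-one | COCOc1c(OC)cc(Br)cc1CC(=O)N1[C@@H](Cc2ccccc2)COC1=O
F7 | step 10 | (4S)-4-benzyl-3-[(2S,3S)-2-[5-bromo-3-methoxy-2-(methoxymethoxy)phenyl]-3-hydroxy-3-(3,5-dimethoxy-4-TIPS-oxyphenyl)propanoyl]-1,3-oxazolidin-2-one | COc1cc([C@H]([C@H](c2cc(Br)cc(OC)c2OCOC)C(=O)N2[C@@H](Cc3ccccc3)COC2=O)O)cc(OC)c1O[Si](C(C)C)(C(C)C)C(C)C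
F8 | step 10 | (1S,2R)-2-[5-bromo-3-methoxy-2-(methoxymethoxy)phenyl]-1-(3,5-dimethoxy-4-TIPS-oxyphenyl)propane-1,3-diol | COc1cc([C@H]([C@H](c2cc(Br)cc(OC)c2OCOC)CO)O)cc(OC)c1O[Si](C(C)C)(C(C)C)C(C)C
F9 | step 10 | [(2S,3R)-5-bromo-2-(3,5-dimethoxy-4-TIPS-oxyphenyl)-7-methoxy-2,3-dihydro-1-benzofuran-3-yl]methanol | COc1cc([C@H]2Oc3c(OC)cc(Br)cc3[C@@H]2CO)cc(OC)c1O[Si](C(C)C)(C(C)C)C(C)C
F10 | step 10 | [(2S,3R)-2-(3,5-dimethoxy-4-TIPS-oxyphenyl)-7-methoxy-5-[(E)-3-(TBS-oxy)prop-1-enyl]-2,3-dihydro-1-benzofuran-3-yl]methanol | COc1cc([C@H]2Oc3c(OC)cc(/C=C/CO[Si](C)(C)C(C)(C)C)cc3[C@@H]2CO)cc(OC)c1O[Si](C(C)C)(C(C)C)C(C)C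
F11 | step 12 | (2S,3R)-2-(3,5-dimethoxy-4-TIPS-oxyphenyl)-3-(hydroxymethyl)-5-[(E)-3-hydroxyprop-1-enyl]-7-methoxy-2,3-dihydro-1-benzofuran | COc1cc([C@H]2Oc3c(OC)cc(/C=C/CO)cc3[C@@H]2CO)cc(OC)c1O[Si](C(C)C)(C(C)C)C(C)C
F12 | step 12 | bis[4-(TBS-oxy)benzoate] of F11 (both primary hydroxyls esterified) | COc1cc([C@H]2Oc3c(OC)cc(/C=C/COC(=O)c4ccc(O[Si](C)(C)C(C)(C)C)cc4)cc3[C@@H]2COC(=O)c2ccc(O[Si](C)(C)C(C)(C)C)cc2)cc(OC)c1O[Si](C(C)C)(C(C)C)C(C)C
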